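The route is built on one disconnection: ring B of the labdane decalin is opened across C5–C10 and C8–C9. A catalytic enantioselective intramolecular Diels–Alder reaction of an achiral trienal closes rings A and B at once and sets C5, C9 and the methyl-bearing quaternary C10. It exploits the fact that these carbons, the trans A/B fusion and C8 (the site of the exocyclic methylene, carried as a silyloxy group) lie on one cyclohexene. The precursor is a dimethyl malonate (C4) bearing an (E,E)-4-silyloxybutadienyl arm (C5–C8) and an (E)-enal arm (C1–C3, C10, C9, C11). C4 and C13 are set later by enolate methylation and asymmetric epoxidation.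

Key step: step 9

Assumption: the oxazaborolidinium ion is taken to bind the s-trans enal through B–O and formyl C–H···O contacts with a catalyst phenyl group covering the re face of C9; the catalyst enantiomer is chosen to deliver the drawn configuration of 14, as checked on the first adduct.

Labdane numbering and α/β descriptors (C20 methyl = β) are used for the bicyclic compounds.

Step 1
Reactants: 1 geranyl acetate
Product: 3 (E)-6-hydroxy-3-methylhex-2-enyl acetate, via aldehyde 2 (not isolated)
Conditions: O3 (1 equiv), CH2Cl2/MeOH, −78 °C; Me2S; then NaBH4, 0 °C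
Reagents that add atoms: ozone, [O-][O+]=O
Why: Ozonolysis with reductive work-up should cleave only the electron-rich 6,7-alkene, because the 2,3-alkene is deactivated by the allylic acetoxy group, and the borohydride reduces the aldehyde without touching the acetate or the E-alkene.

Step 2
Reactants: 3 (E)-6-hydroxy-3-methylhex-2-enyl acetate
Product: 4 (E)-6-iodo-3-methylhex-2-enyl acetate
Conditions: PPh3, I2, imidazole, CH2Cl2, 0 °C → rt
Reagents that add atoms: iodine, [I][I]
Why: Appel iodination converts the primary alcohol into the iodide under buffered neutral conditions that leave the allylic acetate and the E-alkene untouched.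

Step 3
Reactants: 5 dimethyl malonate; 6 2-vinyloxirane (racemic)
Product: 7 dimethyl 2-[(E)-4-hydroxybut-2-enyl]malonate
Conditions: Pd(PPh3)4 (2 mol %), excess 5, THF, 0 °C → rt
Reagents that add atoms: none
Why: Tsuji–Trost allylic alkylation under neutral conditions: zerovalent palladium opens the vinyl epoxide to a π-allyl alkoxide that deprotonates the malonate, which then attacks the distal allyl terminus to give the E-configured 1,4-adduct.

Step 4
Reactants: 7 dimethyl 2-[(E)-4-hydroxybut-2-enyl]malonate; 4 (E)-6-iodo-3-methylhex-2-enyl acetate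
Product: 9 dimethyl 2-[(E)-6-acetoxy-4-methylhex-4-enyl]-2-[(E)-4-hydroxybut-2-enyl]malonate, via sodium enolate 8 (not isolated)
Conditions: NaH (1.0 equiv), THF/DMF, 0 °C; then 4, rt
Reagents that add atoms: none
Why: Malonate alkylation (SN2): the soft sodium enolate is C-alkylated by the primary iodide and creates the quaternary C4, while the far less acidic hydroxyl and the acetate stay untouched.

Step 5
Reactants: 9 dimethyl 2-[(E)-6-acetoxy-4-methylhex-4-enyl]-2-[(E)-4-hydroxybut-2-enyl]malonate
Product: 10 dimethyl 2-[(E)-6-acetoxy-4-methylhex-4-enyl]-2-[(E)-4-oxobut-2-enyl]malonate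
Conditions: activated MnO2, CH2Cl2, rt
Reagents that add atoms: none
Why: Allylic oxidation with MnO2 acts only on the free allylic alcohol and gives the E-enal (any Z isomer converges on it), leaving esters and the acetoxy-bearing alkene alone.

Step 6
Reactants: 10 dimethyl 2-[(E)-6-acetoxy-4-methylhex-4-enyl]-2-[(E)-4-oxobut-2-enyl]malonate
Product: 11 dimethyl 2-[(E)-6-acetoxy-4-methylhex-4-enyl]-2-[(1E,3E)-4-(tert-butyldimethylsilyloxy)buta-1,3-dienyl]malonate
Conditions: TBSOTf, Et3N, CH2Cl2, −78 → 0 °C
Reagents that add atoms: tert-butyldimethylsilyl triflate, CC(C)(C)[Si](C)(C)OS(=O)(=O)C(F)(F)F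
Why: Silyl dienol ether formation by soft enolisation: O-silylation of the s-trans enal and amine deprotonation at the γ-methylene C5 should give the 1-silyloxydiene, with the C7=C8 geometry following from the s-trans enal and the C5=C6 geometry from the bulky quaternary C4 taking the trans position.

Step 7
Reactants: 11 dimethyl 2-[(E)-6-acetoxy-4-methylhex-4-enyl]-2-[(1E,3E)-4-(tert-butyldimethylsilyloxy)buta-1,3-dienyl]malonate
Product: 12 dimethyl 2-[(1E,3E)-4-(tert-butyldimethylsilyloxy)buta-1,3-dienyl]-2-[(E)-6-hydroxy-4-methylhex-4-enyl]malonate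
Conditions: K2CO3 (cat.), MeOH, 0 °C
Reagents that add atoms: none
Why: Transesterification with catalytic methoxide removes the allylic acetate; methanolysis of the methyl malonate is degenerate and the tert-butyldimethylsilyl dienol ether should tolerate brief exposure to carbonate in the cold.

Step 8
Reactants: 12 dimethyl 2-[(1E,3E)-4-(tert-butyldimethylsilyloxy)buta-1,3-dienyl]-2-[(E)-6-hydroxy-4-methylhex-4-enyl]malonate
Product: 13 dimethyl 2-[(1E,3E)-4-(tert-butyldimethylsilyloxy)buta-1,3-dienyl]-2-[(E)-4-methyl-6-oxohex-4-enyl]malonate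
Conditions: activated MnO2, CH2Cl2, rt
Reagents that add atoms: none
Why: Allylic oxidation with neutral MnO2 should give the β,β-disubstituted enal with retention of the E geometry and without attacking the acid-labile silyl dienol ether.

Step 9
Reactants: 13 dimethyl 2-[(1E,3E)-4-(tert-butyldimethylsilyloxy)buta-1,3-dienyl]-2-[(E)-4-methyl-6-oxohex-4-enyl]malonate
Product: 14 dimethyl 8β-(tert-butyldimethylsilyloxy)-11-oxo-12,13,14,15,16,17-hexanorlabd-6-ene-18,19-dioate (trans-fused octalin: 5α-H 10β-CH3 9β-CHO 8β-OSi)
Conditions: the appropriate enantiomer of 3,3-diphenyl-1-(o-tolyl)tetrahydropyrrolo[1,2-c][1,3,2]oxazaborolidinium triflimide (20 mol %; from α,α-diphenylprolinol, o-tolylboronic acid, then HNTf2), CH2Cl2, −78 → −40 °C; Et3N quench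
Reagents that add atoms: none
Why: Proposed new method: coordination of the formyl oxygen of 13 to the cationic boron lowers the enal LUMO, and the tethered silyloxydiene adds in a concerted, asynchronous [4+2] process in which C5–C10 (diene terminus remote from oxygen to the enal β-carbon) runs ahead of C8–C9; the closest known reaction type is the oxazaborolidinium-catalysed enantioselective Diels–Alder reaction of α,β-enals (inter- and intramolecular) together with Lewis acid-promoted intramolecular cycloadditions of 1,7,9-decatrienals, whereas a β,β-disubstituted enal paired with a 1-silyloxydiene in an intramolecular, catalyst-controlled setting has not been shown. Ring B closes as the cyclohexene of the cycloaddition itself (both new bonds formed suprafacially), and ring A closes through the same C5–C10 bond as a six-membered carbocycle spanned by the C1–C4 tether held in a chair exo to the diene (fused, type 1 mode). C9 and C10 are related by the E geometry of the enal (formyl cis to the C20 methyl), C5 is related to C10 by the formyl-endo, tether-exo transition state that gives the trans fusion, C8 follows from the E silyl enol ether (silyloxy cis to formyl), and the absolute sense comes from the catalyst, which leaves the si face of C9 open. The step needs enantioface selectivity, endo selectivity and chemoselectivity for cycloaddition over desilylation or Mukaiyama–Michael addition. These should be secured by the two-point binding of the s-trans enal, by the Lewis acid-enhanced endo preference with the gem-diester preorganising the tether, and by the bulky silyl group with the non-nucleophilic triflimide counter-ion at low temperature. Regiochemistry is fixed by the tether and is also the electronically matched one.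

Step 10
Reactants: 14 dimethyl 8β-(tert-butyldimethylsilyloxy)-11-oxo-12,13,14,15,16,17-hexanorlabd-6-ene-18,19-dioate
Product: 15 dimethyl 8β-(tert-butyldimethylsilyloxy)-13,14,15,16,17-pentanorlabda-6,11-diene-18,19-dioate
Conditions: Ph3PCH3Br, KN(SiMe3)2, THF, −78 → 0 °C
Reagents that add atoms: methyltriphenylphosphonium bromide, C[P+](c1ccccc1)(c1ccccc1)c1ccccc1.[Br-]
Why: Wittig methylenation: the unstabilised ylide should add to the hindered aldehyde in the cold faster than it enolises it, so that C9 keeps its configuration and the C8 silyloxy group is not eliminated, the methyl esters being inert.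

Step 11
Reactants: 15 dimethyl 8β-(tert-butyldimethylsilyloxy)-13,14,15,16,17-pentanorlabda-6,11-diene-18,19-dioate
Product: 16 methyl 8β-(tert-butyldimethylsilyloxy)-13,14,15,16,17-pentanorlabda-6,11-diene-4-carboxylate lacking one C4 ester (C4 epimer mixture)
Conditions: LiCl, H2O, DMSO, 155 °C
Reagents that add atoms: none
Why: Krapcho dealkoxycarbonylation: chloride demethylates one ester by SN2 at the methyl group and the carboxylate loses CO2; the C4 configuration is irrelevant because it is reset in step 12.

Step 12
Reactants: 16 monoester (C4 epimer mixture)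
Product: 18 methyl 8β-(tert-butyldimethylsilyloxy)-13,14,15,16,17-pentanorlabda-6,11-dien-19-oate (4α-CH3 equatorial and 4β-CO2CH3 axial), via lithium enolate 17 (not isolated)
Conditions: LiN(iPr)2, THF, −78 → −20 °C; then MeI, −78 → 0 °C
Reagents that add atoms: iodomethane, CI
Why: Ester enolate alkylation: the exocyclic C4 enolate should be methylated from the α face because the β face is screened by the syn-axial C10 methyl, which places the new methyl equatorial and the ester axial (C4 set by substrate control).

Step 13
Reactants: 19 but-2-yn-1-ol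
Product: 21 (Z)-3-iodobut-2-en-1-ol, via vinylalanate 20 (not isolated)
Conditions: NaAlH2(OCH2CH2OMe)2, Et2O, 0 °C → rt; then I2, −78 °C
Reagents that add atoms: iodine, [I][I]
Why: Hydroxyl-directed trans-hydroalumination of the propargylic alcohol places aluminium on C3 and iodinolysis proceeds with retention, fixing the Z geometry of the iodoalkene.

Step 14
Reactants: 18 methyl 8β-(tert-butyldimethylsilyloxy)-13,14,15,16,17-pentanorlabda-6,11-dien-19-oate; 21 (Z)-3-iodobut-2-en-1-ol
Product: 23 methyl (13Z)-8β-(tert-butyldimethylsilyloxy)-15-hydroxy-17-norlabda-6,13-dien-19-oate, via alkylborane 22 (not isolated)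
Conditions: 9-BBN, THF, 0 °C → rt; then 21, PdCl2(dppf) (5 mol %), AsPh3, Cs2CO3, DMF/H2O, rt
Reagents that add atoms: none
Why: Hydroboration followed by B-alkyl Suzuki–Miyaura coupling: 9-BBN adds only to the monosubstituted vinyl group (boron on C12, the ring alkene being far slower) and the alkylborane couples with the iodoalkene with retention of the Z geometry.

Step 15
Reactants: 23 methyl (13Z)-8β-(tert-butyldimethylsilyloxy)-15-hydroxy-17-norlabda-6,13-dien-19-oate
Product: 24 methyl (13R,14S)-8β-(tert-butyldimethylsilyloxy)-13,14-epoxy-15-hydroxy-17-norlabd-6-en-19-oate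
Conditions: Ti(OiPr)4 (10 mol %), L-(+)-diethyl tartrate (12 mol %), t-BuOOH, 4 Å molecular sieves, CH2Cl2, −20 °C
Reagents that add atoms: tert-butyl hydroperoxide, CC(C)(C)OO
Why: Sharpless asymmetric epoxidation: the titanium tartrate complex delivers oxygen to one face of the Z-allylic alcohol under reagent control, L-(+)-tartrate giving the (13R,14S)-epoxide in the sense established for Z-trisubstituted allylic alcohols, while the ring alkene, not being an allylic alcohol, is untouched.

Step 16
Reactants: 24 methyl (13R,14S)-8β-(tert-butyldimethylsilyloxy)-13,14-epoxy-15-hydroxy-17-norlabd-6-en-19-oate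
Product: 25 methyl (13R,14S)-8β-(tert-butyldimethylsilyloxy)-13,14-epoxy-15-hydroxy-17-norlabdan-19-oate
Conditions: H2 (1 atm), 5% Pt/C, EtOAc, rt
Reagents that add atoms: none
Why: Heterogeneous hydrogenation saturates the only remaining alkene (C6=C7) without stereochemical consequence, platinum being chosen to avoid hydrogenolysis of the allylic silyl ether and of the epoxide.

Step 17
Reactants: 25 methyl (13R,14S)-8β-(tert-butyldimethylsilyloxy)-13,14-epoxy-15-hydroxy-17-norlabdan-19-oate
Product: 27 methyl (13R)-8β-(tert-butyldimethylsilyloxy)-13-hydroxy-17-norlabd-14-en-19-oate, via epoxy iodide 26 (not isolated)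
Conditions: PPh3, I2, imidazole, THF, 0 °C; then Zn dust, EtOH, 50 °C
Reagents that add atoms: none
Why: Appel iodination and zinc insertion into the C–I bond trigger β-elimination with epoxide opening (reductive 1,3-transposition of a 2,3-epoxy alcohol), which unveils the C14=C15 vinyl group and the C13 tertiary alcohol without breaking the C13–O bond, so the 13R configuration is retained.

Step 18
Reactants: 27 methyl (13R)-8β-(tert-butyldimethylsilyloxy)-13-hydroxy-17-norlabd-14-en-19-oate
Product: 28 methyl (13R)-8β,13-dihydroxy-17-norlabd-14-en-19-oate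
Conditions: Bu4NF, THF, 50 °C
Reagents that add atoms: none
Why: Fluoride-induced desilylation frees the secondary C8 alcohol, the hindered axial ester and the tertiary allylic alcohol being stable to these mildly basic conditions.

Step 19
Reactants: 28 methyl (13R)-8β,13-dihydroxy-17-norlabd-14-en-19-oate
Product: 29 methyl (13R)-13-hydroxy-8-oxo-17-norlabd-14-en-19-oate
Conditions: Dess–Martin periodinane, NaHCO3, CH2Cl2, rt
Reagents that add atoms: none
Why: Dess–Martin oxidation under bicarbonate buffer converts the secondary alcohol into the ketone, cannot oxidise the tertiary allylic alcohol and avoids acid that would ionise it or dehydrate the δ-hydroxy ketone.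

Step 20
Reactants: 29 methyl (13R)-13-hydroxy-8-oxo-17-norlabd-14-en-19-oate
Product: 30 methyl (13R)-13-hydroxylabda-8(17),14-dien-19-oate
Conditions: Ph3PCH3Br (excess), KOtBu, toluene, rt → 60 °C
Reagents that add atoms: methyltriphenylphosphonium bromide, C[P+](c1ccccc1)(c1ccccc1)c1ccccc1.[Br-]
Why: Wittig methylenation of the hindered C8 ketone with excess ylide installs the exocyclic C8=C17 alkene; C9 is epimerisable but its equatorial side chain is the thermodynamically preferred arrangement, and the non-enolisable axial ester is inert.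

Step 21
Reactants: 30 methyl (13R)-13-hydroxylabda-8(17),14-dien-19-oate
Product: 31 (13R)-labda-8(17),14-diene-13,19-diol
Conditions: LiAlH4, THF, 0 °C → reflux
Reagents that add atoms: none
Why: Hydride reduction of the hindered axial methyl ester gives the primary C19 alcohol, the alkenes and the tertiary alkoxide being unaffected.

Step 22
Reactants: 31 (13R)-labda-8(17),14-diene-13,19-diol; 32 tigloyl chloride
Product: 33 (13R)-13-hydroxylabda-8(17),14-dien-19-yl (E)-2-methylbut-2-enoate
Conditions: pyridine, DMAP (cat.), CH2Cl2, 0 °C → rt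
Reagents that add atoms: none
Why: Acylation with the acid chloride under nucleophilic catalysis should esterify the primary neopentyl C19 hydroxyl selectively, since the tertiary allylic C13 hydroxyl does not react under these conditions and the E geometry of the tiglate is retained.

Compound list

1 | geranyl acetate, (2E)-3,7-dimethylocta-2,6-dienyl acetate | CC(C)=CCC/C(C)=C/COC(C)=O | starting material
2 | (E)-6-acetoxy-4-methylhex-4-enal (formed in the flask, not isolated) | O=CCC/C(C)=C/COC(C)=O | intermediate
3 | (E)-6-hydroxy-3-methylhex-2-enyl acetate | OCCC/C(C)=C/COC(C)=O | intermediate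
4 | (E)-6-iodo-3-methylhex-2-enyl acetate | ICCC/C(C)=C/COC(C)=O | intermediate
5 | dimethyl malonate | COC(=O)CC(=O)OC | starting material
6 | 2-vinyloxirane (racemic; its stereocentre is lost in step 3) | C=CC1CO1 | starting material
7 | dimethyl 2-[(E)-4-hydroxybut-2-enyl]malonate | COC(=O)C(C/C=C/CO)C(=O)OC | intermediate
8 | sodium enolate of 7 (formed in the flask, not isolated) | [Na+].COC(=O)[C-](C/C=C/CO)C(=O)OC | intermediate
9 | dimethyl 2-[(E)-6-acetoxy-4-methylhex-4-enyl]-2-[(E)-4-hydroxybut-2-enyl]malonate | COC(=O)C(CCC/C(C)=C/COC(C)=O)(C/C=C/CO)C(=O)OC | intermediate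
10 | dimethyl 2-[(E)-6-acetoxy-4-methylhex-4-enyl]-2-[(E)-4-oxobut-2-enyl]malonate | COC(=O)C(CCC/C(C)=C/COC(C)=O)(C/C=C/C=O)C(=O)OC | intermediate
11 | dimethyl 2-[(E)-6-acetoxy-4-methylhex-4-enyl]-2-[(1E,3E)-4-(tert-butyldimethylsilyloxy)buta-1,3-dienyl]malonate | COC(=O)C(CCC/C(C)=C/COC(C)=O)(/C=C/C=C/O[Si](C)(C)C(C)(C)C)C(=O)OC | intermediate
12 | dimethyl 2-[(1E,3E)-4-(tert-butyldimethylsilyloxy)buta-1,3-dienyl]-2-[(E)-6-hydroxy-4-methylhex-4-enyl]malonate | COC(=O)C(CCC/C(C)=C/CO)(/C=C/C=C/O[Si](C)(C)C(C)(C)C)C(=O)OC | intermediate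
13 | dimethyl 2-[(1E,3E)-4-(tert-butyldimethylsilyloxy)buta-1,3-dienyl]-2-[(E)-4-methyl-6-oxohex-4-enyl]malonate (cycloaddition precursor) | O=C/C=C(\C)CCCC(C(=O)OC)(C(=O)OC)/C=C/C=C/O[Si](C)(C)C(C)(C)C | intermediate
14 | dimethyl 8β-(tert-butyldimethylsilyloxy)-11-oxo-12,13,14,15,16,17-hexanorlabd-6-ene-18,19-dioate; trans-fused octalin with 5α-H, 10β-CH3, 9β-CHO and 8β-OSi (the three β groups mutually cis) | O=C[C@H]1[C@@H](O[Si](C)(C)C(C)(C)C)C=C[C@H]2C(C(=O)OC)(C(=O)OC)CCC[C@]12C | intermediate
15 | dimethyl 8β-(tert-butyldimethylsilyloxy)-13,14,15,16,17-pentanorlabda-6,11-diene-18,19-dioate (9β-vinyl) | C=C[C@H]1[C@@H](O[Si](C)(C)C(C)(C)C)C=C[C@H]2C(C(=O)OC)(C(=O)OC)CCC[C@]12C | intermediate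
16 | monoester of 15 after loss of one C4 ester (C4 epimer mixture, C4 left undefined) | C=C[C@H]1[C@@H](O[Si](C)(C)C(C)(C)C)C=C[C@H]2C(C(=O)OC)CCC[C@]12C | intermediate
17 | lithium ester enolate of 16 (formed in the flask, not isolated) | [Li+].C=C[C@H]1[C@@H](O[Si](C)(C)C(C)(C)C)C=C[C@H]2C(=C([O-])OC)CCC[C@]12C | intermediate
18 | methyl 8β-(tert-butyldimethylsilyloxy)-13,14,15,16,17-pentanorlabda-6,11-dien-19-oate (4α-CH3 equatorial, 4β-CO2CH3 axial) | C=C[C@H]1[C@@H](O[Si](C)(C)C(C)(C)C)C=C[C@H]2[C@@](C)(C(=O)OC)CCC[C@]12C | intermediate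
19 | but-2-yn-1-ol | CC#CCO | starting material
20 | cyclic sodium vinylalanate from 19 (formed in the flask, not isolated) | [Na+].CC1=CCO[Al-]1(OCCOC)OCCOC | intermediate
21 | (Z)-3-iodobut-2-en-1-ol | C/C(I)=C/CO | intermediate
22 | B-alkyl-9-borabicyclo[3.3.1]nonane from 18, boron on C12 (formed in the flask, not isolated) | C1CCC2CCCC1B2CC[C@H]1[C@@H](O[Si](C)(C)C(C)(C)C)C=C[C@H]2[C@@](C)(C(=O)OC)CCC[C@]12C | intermediate
23 | methyl (13Z)-8β-(tert-butyldimethylsilyloxy)-15-hydroxy-17-norlabda-6,13-dien-19-oate | OC/C=C(/C)CC[C@H]1[C@@H](O[Si](C)(C)C(C)(C)C)C=C[C@H]2[C@@](C)(C(=O)OC)CCC[C@]12C | intermediate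
24 | methyl (13R,14S)-8β-(tert-butyldimethylsilyloxy)-13,14-epoxy-15-hydroxy-17-norlabd-6-en-19-oate | OC[C@@H]1O[C@]1(C)CC[C@H]1[C@@H](O[Si](C)(C)C(C)(C)C)C=C[C@H]2[C@@](C)(C(=O)OC)CCC[C@]12C | intermediate
25 | methyl (13R,14S)-8β-(tert-butyldimethylsilyloxy)-13,14-epoxy-15-hydroxy-17-norlabdan-19-oate | OC[C@@H]1O[C@]1(C)CC[C@H]1[C@@H](O[Si](C)(C)C(C)(C)C)CC[C@H]2[C@@](C)(C(=O)OC)CCC[C@]12C | intermediate
26 | 15-iodo analogue of 25, same spatial arrangement (formed in the flask, not isolated) | IC[C@@H]1O[C@]1(C)CC[C@H]1[C@@H](O[Si](C)(C)C(C)(C)C)CC[C@H]2[C@@](C)(C(=O)OC)CCC[C@]12C | intermediate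
27 | methyl (13R)-8β-(tert-butyldimethylsilyloxy)-13-hydroxy-17-norlabd-14-en-19-oate | C=C[C@](C)(O)CC[C@H]1[C@@H](O[Si](C)(C)C(C)(C)C)CC[C@H]2[C@@](C)(C(=O)OC)CCC[C@]12C | intermediate
28 | methyl (13R)-8β,13-dihydroxy-17-norlabd-14-en-19-oate | C=C[C@](C)(O)CC[C@H]1[C@@H](O)CC[C@H]2[C@@](C)(C(=O)OC)CCC[C@]12C | intermediate
29 | methyl (13R)-13-hydroxy-8-oxo-17-norlabd-14-en-19-oate | C=C[C@](C)(O)CC[C@H]1C(=O)CC[C@H]2[C@@](C)(C(=O)OC)CCC[C@]12C | intermediate
30 | methyl (13R)-13-hydroxylabda-8(17),14-dien-19-oate | C=C[C@](C)(O)CC[C@H]1C(=C)CC[C@H]2[C@@](C)(C(=O)OC)CCC[C@]12C | intermediate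
31 | (13R)-labda-8(17),14-diene-13,19-diol | C=C[C@](C)(O)CC[C@H]1C(=C)CC[C@H]2[C@@](C)(CO)CCC[C@]12C | intermediate
32 | tigloyl chloride, (E)-2-methylbut-2-enoyl chloride | C/C=C(\C)C(Cl)=O | starting material
33 | (13R)-13-hydroxylabda-8(17),14-dien-19-yl (E)-2-methylbut-2-enoate (CNP0313179.1) | C=C[C@](C)(O)CC[C@H]1C(=C)CC[C@H]2[C@@](C)(COC(=O)/C(C)=C/C)CCC[C@]12C | target

Total step count: 22. Longest linear sequence: 20 steps (from 1 through steps 1, 2, 4–12 and 14–22).

Steps most likely to fail

Step 9 (bears the label). Facial discrimination by the catalyst may be poor with the slow β,β-disubstituted enal, or the acid may strip or divert the silyl dienol ether (protodesilylation, Mukaiyama–Michael addition) before cycloaddition. The fallback sets out from 13 and uses known chemistry only. Cyclisation with Me2AlCl in CH2Cl2 at −78 °C (Lewis acid-promoted intramolecular Diels–Alder reaction of a 1,7,9-decatrienal, endo mode) should give the racemic trans-fused adduct F1. Reduction with NaBH4 in MeOH gives the racemic primary alcohol F2. Esterification with (S)-O-methylmandelic acid (DCC, DMAP) and separation of the diastereomeric esters by chromatography or crystallisation provides the (S)-O-methylmandelate of the required enantiomer F3. Methanolysis (K2CO3, MeOH, 0 °C) releases the enantiopure alcohol F4, and oxidation with Dess–Martin periodinane (NaHCO3) returns to the route at 14.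

Step 10. Base-induced elimination of the silanol across C8–C9 (the C9 hydrogen and the C8 silyloxy group are trans-diaxial and the product would be a conjugated dienal) or epimerisation at C9 may outrun ylide addition to the hindered aldehyde. The fallback sets out from 14. Addition of Me3SiCH2MgCl premixed with anhydrous CeCl3 in THF at −78 °C (weakly basic organocerium addition) should give the β-hydroxysilane F5, and Peterson syn-elimination with KH in THF at 0 °C comes back to the route at 15.

Step 12. The facial bias of the enolate methylation may be insufficient because the C6=C7 alkene flattens ring B, which would give the C4 epimer with an axial methyl group. The fallback sets out from 15 and bypasses steps 11 and 12. Selective reduction of the less hindered equatorial ester of the gem-diester with LiAlH(OtBu)3 in refluxing THF (the axial ester is shielded by the syn-axial C10 methyl) should give the hydroxy ester F6. Appel iodination (PPh3, I2, imidazole, toluene, 80 °C) gives the neopentyl iodide F7, and radical reduction with Bu3SnH and AIBN converts CH2I into the equatorial methyl group, coming back to the route at 18.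

Further compounds

F1 | step 9 | racemic trans-fused adduct (racemate of 14, both enantiomers written) | O=C[C@H]1[C@@H](O[Si](C)(C)C(C)(C)C)C=C[C@H]2C(C(=O)OC)(C(=O)OC)CCC[C@]12C.O=C[C@@H]1[C@H](O[Si](C)(C)C(C)(C)C)C=C[C@@H]2C(C(=O)OC)(C(=O)OC)CCC[C@@]12C
F2 | step 9 | racemic primary alcohol from F1 (both enantiomers written) | OC[C@H]1[C@@H](O[Si](C)(C)C(C)(C)C)C=C[C@H]2C(C(=O)OC)(C(=O)OC)CCC[C@]12C.OC[C@@H]1[C@H](O[Si](C)(C)C(C)(C)C)C=C[C@@H]2C(C(=O)OC)(C(=O)OC)CCC[C@@]12C
F3 | step 9 | (S)-O-methylmandelate of the required enantiomer | CO[C@H](C(=O)OC[C@H]1[C@@H](O[Si](C)(C)C(C)(C)C)C=C[C@H]2C(C(=O)OC)(C(=O)OC)CCC[C@]12C)c1ccccc1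
F4 | step 9 | enantiopure primary alcohol (C11 alcohol corresponding to 14) | OC[C@H]1[C@@H](O[Si](C)(C)C(C)(C)C)C=C[C@H]2C(C(=O)OC)(C(=O)OC)CCC[C@]12C
F5 | step 10 | β-hydroxysilane from 14 (C11 epimers, C11 left undefined) | C[Si](C)(C)CC(O)[C@H]1[C@@H](O[Si](C)(C)C(C)(C)C)C=C[C@H]2C(C(=O)OC)(C(=O)OC)CCC[C@]12C
F6 | step 12 | hydroxy ester from 15 (4α-CH2OH equatorial, 4β-CO2CH3 axial) | C=C[C@H]1[C@@H](O[Si](C)(C)C(C)(C)C)C=C[C@H]2[C@@](CO)(C(=O)OC)CCC[C@]12C
F7 | step 12 | neopentyl iodide from F6 (4α-CH2I) | C=C[C@H]1[C@@H](O[Si](C)(C)C(C)(C)C)C=C[C@H]2[C@@](CI)(C(=O)OC)CCC[C@]12C
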